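**Plan**

1. The C40 ester is cut at C11=C12 and C11'=C12' (two Wittig reactions) into a β-end C15 phosphonium salt that already carries the palmitate, the C10 trienedial, and a silyl-protected ε-end C15 phosphonium salt.
2. The ε-end is cut at C7'=C8' (HWE) back to a ring aldehyde; with the ring taken to the C3' enol-ether level (C3'–OSi, C3'=C4'), it is cut at C1'–C2' and C5'–C6' into prenal and a 2-silyloxypenta-1,3-diene.
3. Enabling feature: in the ε-ring the oxygen at C3' is 1,4 to C6', which bears the chain carbon C7' (a latent formyl), the C5' methyl is 1,2 to C6', and the gem-dimethyl carbon C1' is its other neighbour. This is a Diels–Alder retron in which both diene substituents direct the same regiochemistry.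
4. Forward: the β-ring is bought (actinol) and never opened; palmitoylation, enol triflate, Suzuki coupling, salt formation and Wittig reaction with the C10 dial give the C25 aldehyde. The ε-ring, the only ring closed and the last to appear, arises in the cycloaddition; HWE, Saegusa–Ito oxidation, CBS reduction, silylation, reduction and salt formation follow, then the final Wittig reaction and desilylation.
5. Stereochemistry: C3 from the chiral pool; C6' from the catalyst-controlled cycloaddition; C3' from reagent-controlled ketone reduction (trans to the chain); E-alkenes from Suzuki/HWE/Wittig steps plus Z→E equilibration.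

Key step: step 8

Remark: the enantiomer of the prolinol-derived oxazaborolidinium is chosen so that its formyl C–H···O binding exposes the Cα Si face of prenal; 15 and 18 are drawn as the endo (cis) diastereomers, and any exo epimer at ring C2 converges in step 10.

**Route**

Step 1
Reactants: 1 (4R,6R)-4-hydroxy-2,2,6-trimethylcyclohexanone (actinol); 2 hexadecanoyl (palmitoyl) chloride
Product: 3 (1R,3R)-3,5,5-trimethyl-4-oxocyclohexyl hexadecanoate
Conditions: pyridine, DMAP (cat.), CH2Cl2, 0 °C → rt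
Reagents that add atoms: none
Why: DMAP-catalysed acylation of the unhindered secondary alcohol by the acid chloride should be clean and touches no stereocenter; the palmitate then serves as its own protecting group throughout the β-branch.

Step 2
Reactants: 3 (1R,3R)-3,5,5-trimethyl-4-oxocyclohexyl hexadecanoate
Product: 4 (1R)-3,5,5-trimethyl-4-{[(trifluoromethyl)sulfonyl]oxy}cyclohex-3-en-1-yl hexadecanoate
Conditions: Tf2O, 2,6-di-tert-butyl-4-methylpyridine, CH2Cl2, 0 °C → rt
Reagents that add atoms: trifluoromethanesulfonic anhydride O=S(=O)(OS(=O)(=O)C(F)(F)F)C(F)(F)F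
Why: Enol triflate formation with Tf2O and a hindered pyridine needs no strong base, so the ester survives; the ketone has only one enolisable α-carbon (the other is quaternary), so a single regioisomer should form, and the methyl-bearing stereocenter is deliberately erased.

Step 3
Reactants: 5 (E)-3-methylpent-2-en-4-yn-1-ol
Product: 6 (2E,4E)-3-methyl-5-(4,4,5,5-tetramethyl-1,3,2-dioxaborolan-2-yl)penta-2,4-dien-1-ol
Conditions: B2pin2, CuCl (5 mol %), Xantphos (5 mol %), NaOt-Bu (10 mol %), MeOH (2 equiv), THF, rt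
Reagents that add atoms: bis(pinacolato)diboron CC1(C)OB(OC1(C)C)B1OC(C)(C)C(C)(C)O1
Why: Copper-catalysed formal hydroboration (syn borylcupration of the terminal alkyne with boron at the terminal carbon, then protonolysis by MeOH) should give the (E)-alkenyl boronate without touching the trisubstituted alkene or the free hydroxyl.

Step 4
Reactants: 4 (1R)-3,5,5-trimethyl-4-{[(trifluoromethyl)sulfonyl]oxy}cyclohex-3-en-1-yl hexadecanoate; 6 (2E,4E)-3-methyl-5-(4,4,5,5-tetramethyl-1,3,2-dioxaborolan-2-yl)penta-2,4-dien-1-ol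
Product: 7 (1R)-4-[(1E,3E)-5-hydroxy-3-methylpenta-1,3-dien-1-yl]-3,5,5-trimethylcyclohex-3-en-1-yl hexadecanoate
Conditions: Pd(OAc)2 (5 mol %), SPhos (10 mol %), K3PO4, THF/H2O, 50 °C
Reagents that add atoms: none
Why: Suzuki–Miyaura coupling of the hindered tetrasubstituted enol triflate is enabled by a bulky dialkylbiarylphosphine and retains the (E,E)-geometry of the boronate; the mild phosphate base should spare the palmitate.

Step 5
Reactants: 7 (1R)-4-[(1E,3E)-5-hydroxy-3-methylpenta-1,3-dien-1-yl]-3,5,5-trimethylcyclohex-3-en-1-yl hexadecanoate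
Product: 8 {(2E,4E)-5-[(4R)-4-(hexadecanoyloxy)-2,6,6-trimethylcyclohex-1-en-1-yl]-3-methylpenta-2,4-dien-1-yl}triphenylphosphonium bromide
Conditions: PPh3·HBr, CH2Cl2, rt
Reagents that add atoms: triphenylphosphine hydrobromide [Br-].c1ccc(cc1)[PH+](c1ccccc1)c1ccccc1
Why: Ionisation of the primary dienylic alcohol by HBr and capture of the pentadienyl cation by PPh3 at the primary terminus is the standard phosphonium salt formation for C15 Wittig salts; the homoallylic secondary ester is not ionised.

Step 6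
Reactants: 8 {(2E,4E)-5-[(4R)-4-(hexadecanoyloxy)-2,6,6-trimethylcyclohex-1-en-1-yl]-3-methylpenta-2,4-dien-1-yl}triphenylphosphonium bromide; 9 (2E,4E,6E)-2,7-dimethylocta-2,4,6-trienedial
Product: 11 (3R)-12'-oxo-12'-apo-β-caroten-3-yl hexadecanoate, via phosphorus ylide 10 (not isolated)
Conditions: NaHMDS, THF, −78 °C; ylide added to 9 (3 equiv), −78 → 0 °C; then I2 (cat.), CH2Cl2, rt, daylight
Reagents that add atoms: none
Why: Wittig olefination of the semi-stabilised ylide with excess symmetrical dialdehyde (inverse addition) should give the mono-adduct, the low-temperature amide base leaving the ester untouched; iodine-catalysed equilibration should convert the (11Z) component into the all-E apocarotenal.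

Step 7
Reactants: 12 (E)-pent-3-en-2-one
Product: 13 triisopropyl{[(3E)-penta-1,3-dien-2-yl]oxy}silane
Conditions: TIPSOTf, Et3N, CH2Cl2, 0 °C
Reagents that add atoms: triisopropylsilyl trifluoromethanesulfonate CC(C)[Si](OS(=O)(=O)C(F)(F)F)(C(C)C)C(C)C
Why: Soft enolisation (silyl triflate/amine) silylates the enone oxygen and removes an α'-methyl proton, giving the cross-conjugated 2-silyloxy diene as with methyl vinyl ketone; the bulky TIPS group is chosen to resist silyl transfer in step 8.

Step 8
Reactants: 13 triisopropyl{[(3E)-penta-1,3-dien-2-yl]oxy}silane; 14 3-methylbut-2-enal (prenal)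
Product: 15 (1S,2S)-2,6,6-trimethyl-4-[(triisopropylsilyl)oxy]cyclohex-3-ene-1-carbaldehyde (formyl and 2-methyl cis)
Conditions: o-tolyl-oxazaborolidine (diphenylprolinol-derived, 20 mol %, the enantiomer that furnishes (1S,2S)-15), Tf2NH (20 mol %), CH2Cl2, −78 → −40 °C; Et3N quench
Reagents that add atoms: none
Why: Proposed new method: the cationic oxazaborolidinium binds prenal at the formyl group (s-trans enal) and lowers its LUMO enough for a normal-demand, strongly asynchronous [4+2] addition in which the unsubstituted CH2 terminus of the 2-silyloxy diene (largest HOMO coefficient) attacks the β-carbon first, so that the quaternary C1' is built by the least hindered diene carbon and the C5'–C6' bond then closes the ring. The closest known reactions are oxazaborolidinium-catalysed enantioselective Diels–Alder reactions of α- or β-monosubstituted enals with 2-(triisopropylsilyloxy)dienes and the Lewis-acid-promoted cycloaddition of β,β-dimethyl enones with (E)-penta-1,3-diene; a β,β-disubstituted acyclic enal has not been used in the asymmetric variant. The ε-ring is closed in one intermolecular [4+2] event (bonds C1'–C2' and C5'–C6', six ring atoms from a four-carbon and a two-carbon unit). C6' (ring C1) is set by the catalyst, which shields one face of Cα so that the diene adds to the Si face, while C5' (ring C2) follows from the (E)-diene geometry and the endo mode and is erased in step 10, so both diastereomers converge. The step needs regioselectivity, secured because the 2-silyloxy group (para-directing) and the 4-methyl group (ortho-directing) reinforce each other, and cycloaddition instead of 1,2-addition to the formyl group, favoured by the non-transferable TIPS group and the low temperature.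

Step 9
Reactants: 15 (1S,2S)-2,6,6-trimethyl-4-[(triisopropylsilyl)oxy]cyclohex-3-ene-1-carbaldehyde; 16 ethyl (E)-4-(diethoxyphosphoryl)-3-methylbut-2-enoate
Product: 18 ethyl (2E,4E)-3-methyl-5-{(1S,2R)-2,6,6-trimethyl-4-[(triisopropylsilyl)oxy]cyclohex-3-en-1-yl}penta-2,4-dienoate, via lithiated phosphonate 17 (not isolated)
Conditions: 16, LiHMDS, THF, −78 °C; then 15, −78 → 0 °C
Reagents that add atoms: none
Why: Horner–Wadsworth–Emmons olefination of the hindered aldehyde with the pre-formed lithium anion of the vinylogous phosphonoacetate at low temperature should give the (2E,4E)-dienoate faster than the formyl-bearing stereocenter (C6') can enolise; the TIPS enol ether is inert to these conditions.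

Step 10
Reactants: 18 ethyl (2E,4E)-3-methyl-5-{(1S,2R)-2,6,6-trimethyl-4-[(triisopropylsilyl)oxy]cyclohex-3-en-1-yl}penta-2,4-dienoate
Product: 19 ethyl (2E,4E)-3-methyl-5-[(1R)-2,6,6-trimethyl-4-oxocyclohex-2-en-1-yl]penta-2,4-dienoate
Conditions: Pd(OAc)2 (1.1 equiv), MeCN/CH2Cl2, rt → 40 °C
Reagents that add atoms: none
Why: Saegusa–Ito oxidation: palladation of the silyl enol ether at C4' is followed by β-hydride elimination, which can only take the C5' hydrogen, so the C4'=C5' enone forms regiospecifically, the auxiliary C5' stereocenter is removed and C6' is not touched.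

Step 11
Reactants: 19 ethyl (2E,4E)-3-methyl-5-[(1R)-2,6,6-trimethyl-4-oxocyclohex-2-en-1-yl]penta-2,4-dienoate
Product: 20 ethyl (2E,4E)-5-[(1R,4R)-4-hydroxy-2,6,6-trimethylcyclohex-2-en-1-yl]-3-methylpenta-2,4-dienoate
Conditions: (S)-2-methyl-CBS-oxazaborolidine (0.5 equiv), catecholborane, toluene, −78 °C; aqueous work-up
Reagents that add atoms: none
Why: Corey–Bakshi–Shibata reduction: with the alkenyl carbon as the large and the C2' methylene as the small carbonyl substituent, the (S)-oxazaborolidine should deliver hydride to the face that places the new hydroxyl trans to the C6' side chain, i.e. (3'R), under reagent control and with 1,2-selectivity; catecholborane does not reduce the dienoate at −78 °C.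

Step 12
Reactants: 20 ethyl (2E,4E)-5-[(1R,4R)-4-hydroxy-2,6,6-trimethylcyclohex-2-en-1-yl]-3-methylpenta-2,4-dienoate
Product: 21 ethyl (2E,4E)-5-[(1R,4R)-4-{[tert-butyl(dimethyl)silyl]oxy}-2,6,6-trimethylcyclohex-2-en-1-yl]-3-methylpenta-2,4-dienoate
Conditions: TBSCl, imidazole, DMF, rt
Reagents that add atoms: tert-butyldimethylsilyl chloride CC(C)(C)[Si](C)(C)Cl
Why: Standard silylation masks the acid-sensitive allylic 3'-hydroxyl as a TBS ether that survives hydride, Appel and ylide conditions and can be removed at the end without touching the palmitate.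

Step 13
Reactants: 21 ethyl (2E,4E)-5-[(1R,4R)-4-{[tert-butyl(dimethyl)silyl]oxy}-2,6,6-trimethylcyclohex-2-en-1-yl]-3-methylpenta-2,4-dienoate
Product: 22 (2E,4E)-5-[(1R,4R)-4-{[tert-butyl(dimethyl)silyl]oxy}-2,6,6-trimethylcyclohex-2-en-1-yl]-3-methylpenta-2,4-dien-1-ol
Conditions: DIBAL-H (2.2 equiv), CH2Cl2, −78 °C; Rochelle salt work-up
Reagents that add atoms: none
Why: DIBAL-H reduction of the conjugated ester proceeds by 1,2-delivery at low temperature to the primary dienylic alcohol without conjugate reduction or loss of alkene geometry.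

Step 14
Reactants: 22 (2E,4E)-5-[(1R,4R)-4-{[tert-butyl(dimethyl)silyl]oxy}-2,6,6-trimethylcyclohex-2-en-1-yl]-3-methylpenta-2,4-dien-1-ol
Product: 24 {(2E,4E)-5-[(1R,4R)-4-{[tert-butyl(dimethyl)silyl]oxy}-2,6,6-trimethylcyclohex-2-en-1-yl]-3-methylpenta-2,4-dien-1-yl}triphenylphosphonium bromide, via allylic bromide 23 (not isolated)
Conditions: CBr4, PPh3, 2,6-lutidine (cat.), CH2Cl2, −20 °C; then PPh3, rt
Reagents that add atoms: carbon tetrabromide BrC(Br)(Br)Br; triphenylphosphine c1ccc(cc1)P(c1ccccc1)c1ccccc1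
Why: Appel bromination under neutral conditions followed by SN2 displacement with PPh3 converts the dienylic alcohol into the Wittig salt without the Brønsted acid that would ionise the allylic C3' ether.

Step 15
Reactants: 24 {(2E,4E)-5-[(1R,4R)-4-{[tert-butyl(dimethyl)silyl]oxy}-2,6,6-trimethylcyclohex-2-en-1-yl]-3-methylpenta-2,4-dien-1-yl}triphenylphosphonium bromide; 11 (3R)-12'-oxo-12'-apo-β-caroten-3-yl hexadecanoate
Product: 26 (3R,3'R,6'R)-3'-{[tert-butyl(dimethyl)silyl]oxy}-β,ε-caroten-3-yl hexadecanoate, via phosphorus ylide 25 (not isolated)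
Conditions: NaHMDS, THF, −78 °C; then 11, −78 → 0 °C; then n-heptane, 90 °C, N2, dark
Reagents that add atoms: none
Why: Wittig olefination joins C11' to C12' and completes the C40 chain; the (11'Z)/(11'E) mixture from the semi-stabilised ylide should converge thermally on the all-E polyene, and neither the ester nor the silyl ether is affected at −78 °C.

Step 16
Reactants: 26 (3R,3'R,6'R)-3'-{[tert-butyl(dimethyl)silyl]oxy}-β,ε-caroten-3-yl hexadecanoate
Product: 27 (3R,3'R,6'R)-3'-hydroxy-β,ε-caroten-3-yl hexadecanoate (lutein 3-O-palmitate)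
Conditions: TBAF, AcOH (1:1), THF, 0 °C → rt, dark
Reagents that add atoms: none
Why: Fluoride-mediated desilylation buffered with acetic acid should free the 3'-hydroxyl without acyl cleavage (the two oxygens sit on different rings, so no migration is possible) and without the acid that epimerises or dehydrates the allylic ε-ring alcohol.

**Compound list**

1 | (4R,6R)-4-hydroxy-2,2,6-trimethylcyclohexanone (actinol) | O[C@@H]1C[C@@H](C)C(=O)C(C)(C)C1 | starting material
2 | hexadecanoyl (palmitoyl) chloride | CCCCCCCCCCCCCCCC(=O)Cl | starting material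
3 | (1R,3R)-3,5,5-trimethyl-4-oxocyclohexyl hexadecanoate | CCCCCCCCCCCCCCCC(=O)O[C@@H]1C[C@@H](C)C(=O)C(C)(C)C1 | intermediate
4 | (1R)-3,5,5-trimethyl-4-{[(trifluoromethyl)sulfonyl]oxy}cyclohex-3-en-1-yl hexadecanoate | CCCCCCCCCCCCCCCC(=O)O[C@@H]1CC(C)=C(OS(=O)(=O)C(F)(F)F)C(C)(C)C1 | intermediate
5 | (E)-3-methylpent-2-en-4-yn-1-ol | C#C/C(C)=C/CO | starting material
6 | (2E,4E)-3-methyl-5-(4,4,5,5-tetramethyl-1,3,2-dioxaborolan-2-yl)penta-2,4-dien-1-ol | CC1(C)OB(/C=C/C(C)=C/CO)OC1(C)C | intermediate
7 | (1R)-4-[(1E,3E)-5-hydroxy-3-methylpenta-1,3-dien-1-yl]-3,5,5-trimethylcyclohex-3-en-1-yl hexadecanoate | CCCCCCCCCCCCCCCC(=O)O[C@@H]1CC(C)=C(/C=C/C(C)=C/CO)C(C)(C)C1 | intermediate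
8 | {(2E,4E)-5-[(4R)-4-(hexadecanoyloxy)-2,6,6-trimethylcyclohex-1-en-1-yl]-3-methylpenta-2,4-dien-1-yl}triphenylphosphonium bromide | CCCCCCCCCCCCCCCC(=O)O[C@@H]1CC(C)=C(/C=C/C(C)=C/C[P+](c2ccccc2)(c3ccccc3)c4ccccc4)C(C)(C)C1.[Br-] | intermediate
9 | (2E,4E,6E)-2,7-dimethylocta-2,4,6-trienedial | O=C/C(C)=C/C=C/C=C(C)/C=O | starting material
10 | phosphorus ylide of 8 | CCCCCCCCCCCCCCCC(=O)O[C@@H]1CC(C)=C(/C=C/C(C)=C/C=P(c2ccccc2)(c3ccccc3)c4ccccc4)C(C)(C)C1 | intermediate
11 | (3R)-12'-oxo-12'-apo-β-caroten-3-yl hexadecanoate | CCCCCCCCCCCCCCCC(=O)O[C@@H]1CC(C)=C(/C=C/C(C)=C/C=C/C(C)=C/C=C/C=C(C)/C=O)C(C)(C)C1 | intermediate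
12 | (E)-pent-3-en-2-one | C/C=C/C(C)=O | starting material
13 | triisopropyl{[(3E)-penta-1,3-dien-2-yl]oxy}silane | C/C=C/C(=C)O[Si](C(C)C)(C(C)C)C(C)C | intermediate
14 | 3-methylbut-2-enal (prenal) | CC(C)=CC=O | starting material
15 | (1S,2S)-2,6,6-trimethyl-4-[(triisopropylsilyl)oxy]cyclohex-3-ene-1-carbaldehyde | O=C[C@H]1[C@@H](C)C=C(O[Si](C(C)C)(C(C)C)C(C)C)CC1(C)C | intermediate
16 | ethyl (E)-4-(diethoxyphosphoryl)-3-methylbut-2-enoate | CCOC(=O)/C=C(C)/CP(=O)(OCC)OCC | starting material
17 | lithium salt of 16 (carbanion α to phosphorus) | [Li+].CCOC(=O)/C=C(C)/[CH-]P(=O)(OCC)OCC | intermediate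
18 | ethyl (2E,4E)-3-methyl-5-{(1S,2R)-2,6,6-trimethyl-4-[(triisopropylsilyl)oxy]cyclohex-3-en-1-yl}penta-2,4-dienoate | CCOC(=O)/C=C(C)/C=C/[C@H]1[C@@H](C)C=C(O[Si](C(C)C)(C(C)C)C(C)C)CC1(C)C | intermediate
19 | ethyl (2E,4E)-3-methyl-5-[(1R)-2,6,6-trimethyl-4-oxocyclohex-2-en-1-yl]penta-2,4-dienoate | CCOC(=O)/C=C(C)/C=C/[C@H]1C(C)=CC(=O)CC1(C)C | intermediate
20 | ethyl (2E,4E)-5-[(1R,4R)-4-hydroxy-2,6,6-trimethylcyclohex-2-en-1-yl]-3-methylpenta-2,4-dienoate | CCOC(=O)/C=C(C)/C=C/[C@H]1C(C)=C[C@H](O)CC1(C)C | intermediate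
21 | ethyl (2E,4E)-5-[(1R,4R)-4-{[tert-butyl(dimethyl)silyl]oxy}-2,6,6-trimethylcyclohex-2-en-1-yl]-3-methylpenta-2,4-dienoate | CCOC(=O)/C=C(C)/C=C/[C@H]1C(C)=C[C@H](O[Si](C)(C)C(C)(C)C)CC1(C)C | intermediate
22 | (2E,4E)-5-[(1R,4R)-4-{[tert-butyl(dimethyl)silyl]oxy}-2,6,6-trimethylcyclohex-2-en-1-yl]-3-methylpenta-2,4-dien-1-ol | OC/C=C(C)/C=C/[C@H]1C(C)=C[C@H](O[Si](C)(C)C(C)(C)C)CC1(C)C | intermediate
23 | tert-butyl{[(1R,4R)-4-[(1E,3E)-5-bromo-3-methylpenta-1,3-dien-1-yl]-3,5,5-trimethylcyclohex-2-en-1-yl]oxy}dimethylsilane | BrC/C=C(C)/C=C/[C@H]1C(C)=C[C@H](O[Si](C)(C)C(C)(C)C)CC1(C)C | intermediate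
24 | {(2E,4E)-5-[(1R,4R)-4-{[tert-butyl(dimethyl)silyl]oxy}-2,6,6-trimethylcyclohex-2-en-1-yl]-3-methylpenta-2,4-dien-1-yl}triphenylphosphonium bromide | [Br-].c2ccccc2[P+](c3ccccc3)(c4ccccc4)C/C=C(C)/C=C/[C@H]1C(C)=C[C@H](O[Si](C)(C)C(C)(C)C)CC1(C)C | intermediate
25 | phosphorus ylide of 24 | c2ccccc2P(c3ccccc3)(c4ccccc4)=C/C=C(C)/C=C/[C@H]1C(C)=C[C@H](O[Si](C)(C)C(C)(C)C)CC1(C)C | intermediate
26 | (3R,3'R,6'R)-3'-{[tert-butyl(dimethyl)silyl]oxy}-β,ε-caroten-3-yl hexadecanoate | CCCCCCCCCCCCCCCC(=O)O[C@@H]1CC(C)=C(/C=C/C(C)=C/C=C/C(C)=C/C=C/C=C(C)/C=C/C=C(C)/C=C/[C@H]2C(C)=C[C@H](O[Si](C)(C)C(C)(C)C)CC2(C)C)C(C)(C)C1 | intermediate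
27 | (3R,3'R,6'R)-3'-hydroxy-β,ε-caroten-3-yl hexadecanoate | CCCCCCCCCCCCCCCC(=O)O[C@@H]1CC(C)=C(/C=C/C(C)=C/C=C/C(C)=C/C=C/C=C(C)/C=C/C=C(C)/C=C/[C@H]2C(C)=C[C@H](O)CC2(C)C)C(C)(C)C1 | target

**Totals**

Total steps: 16. Longest linear sequence: 10 steps (12 → 27, steps 7–16).

**Steps most likely to fail**

1. Step 8 (key cycloaddition). The cycloaddition may be too slow with the β,β-disubstituted enal, 1,2-addition of the silyl dienol ether to the formyl group may compete, or facial discrimination may be poor. The fallback closes the ring by the classical Lewis-acid Michael–aldol annulation (ZnCl2, heptane, reflux, water separator) of commercial mesityl oxide with commercial ethyl acetoacetate. This should give racemic ethyl 2,6,6-trimethyl-4-oxocyclohex-2-ene-1-carboxylate F1, in which C6' is still configurationally labile. (S)-CBS/catecholborane reduction sets C3' as (R) in both enantiomers and should turn the racemate into ethyl (1R,4R)-4-hydroxy-2,6,6-trimethylcyclohex-2-ene-1-carboxylate F2 and its cis diastereomer ethyl (1S,4R)-4-hydroxy-2,6,6-trimethylcyclohex-2-ene-1-carboxylate F3, which are separated by chromatography. F2 is silylated (TBSCl, imidazole) to ethyl (1R,4R)-4-{[tert-butyl(dimethyl)silyl]oxy}-2,6,6-trimethylcyclohex-2-ene-1-carboxylate F4, reduced with DIBAL-H at −78 °C to (1R,4R)-4-{[tert-butyl(dimethyl)silyl]oxy}-2,6,6-trimethylcyclohex-2-ene-1-carbaldehyde F5, and olefinated with 17 (from 16). This fallback does not branch from a compound of the ε-branch: it replaces 12–15 and 18–20, draws only on 16 among the numbered compounds, and comes back to the route at 21.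

2. Step 9 (HWE on the epimerisable aldehyde). Base-induced epimerisation at the formyl-bearing carbon during a slow addition to the hindered aldehyde would erode the enantiomeric purity set in step 8. The fallback sets out from 15 and uses a base-free Wittig reaction with the stabilised ylide 1-(triphenylphosphoranylidene)propan-2-one (toluene, 90 °C), which should give (E)-4-{(1S,2R)-2,6,6-trimethyl-4-[(triisopropylsilyl)oxy]cyclohex-3-en-1-yl}but-3-en-2-one F6. An HWE reaction of this methyl ketone with triethyl phosphonoacetate/NaH (THF) then builds the trisubstituted alkene and comes back to the route at 18 after removal of the (2Z)-isomer.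

3. Step 11 (CBS reduction). Facial selectivity may be poor if the intrinsic bias of the ring (hydride approach anti to the axial C1' methyl or to the side chain) opposes the catalyst. The fallback sets out from 19 and uses substrate-controlled Luche reduction (NaBH4, CeCl3, MeOH, −78 °C); the cis alcohol ethyl (2E,4E)-5-[(1R,4S)-4-hydroxy-2,6,6-trimethylcyclohex-2-en-1-yl]-3-methylpenta-2,4-dienoate F7 is separated from any 20 formed. Mitsunobu inversion (4-nitrobenzoic acid, DIAD, PPh3, THF) should give (1R,4R)-4-[(1E,3E)-5-ethoxy-3-methyl-5-oxopenta-1,3-dien-1-yl]-3,5,5-trimethylcyclohex-2-en-1-yl 4-nitrobenzoate F8, and ethanolysis (K2CO3, EtOH) comes back to the route at 20.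

**Further compounds**

F1 | step 8 | ethyl 2,6,6-trimethyl-4-oxocyclohex-2-ene-1-carboxylate (racemic) | CCOC(=O)C1C(C)=CC(=O)CC1(C)C
F2 | step 8 | ethyl (1R,4R)-4-hydroxy-2,6,6-trimethylcyclohex-2-ene-1-carboxylate | CCOC(=O)[C@H]1C(C)=C[C@H](O)CC1(C)C
F3 | step 8 | ethyl (1S,4R)-4-hydroxy-2,6,6-trimethylcyclohex-2-ene-1-carboxylate | CCOC(=O)[C@@H]1C(C)=C[C@H](O)CC1(C)C
F4 | step 8 | ethyl (1R,4R)-4-{[tert-butyl(dimethyl)silyl]oxy}-2,6,6-trimethylcyclohex-2-ene-1-carboxylate | CCOC(=O)[C@H]1C(C)=C[C@H](O[Si](C)(C)C(C)(C)C)CC1(C)C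
F5 | step 8 | (1R,4R)-4-{[tert-butyl(dimethyl)silyl]oxy}-2,6,6-trimethylcyclohex-2-ene-1-carbaldehyde | O=C[C@H]1C(C)=C[C@H](O[Si](C)(C)C(C)(C)C)CC1(C)C
F6 | step 9 | (E)-4-{(1S,2R)-2,6,6-trimethyl-4-[(triisopropylsilyl)oxy]cyclohex-3-en-1-yl}but-3-en-2-one | CC(=O)/C=C/[C@H]1[C@@H](C)C=C(O[Si](C(C)C)(C(C)C)C(C)C)CC1(C)C
F7 | step 11 | ethyl (2E,4E)-5-[(1R,4S)-4-hydroxy-2,6,6-trimethylcyclohex-2-en-1-yl]-3-methylpenta-2,4-dienoate | CCOC(=O)/C=C(C)/C=C/[C@H]1C(C)=C[C@@H](O)CC1(C)C
F8 | step 11 | (1R,4R)-4-[(1E,3E)-5-ethoxy-3-methyl-5-oxopenta-1,3-dien-1-yl]-3,5,5-trimethylcyclohex-2-en-1-yl 4-nitrobenzoate | CCOC(=O)/C=C(C)/C=C/[C@H]1C(C)=C[C@H](OC(=O)c2ccc(cc2)[N+](=O)[O-])CC1(C)C
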